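**Plan**

- Retrosynthesis: remove both acetonides; undo the C4a–H/C5–H reduction; cut C1–C8a of ring A by a retro-[3,3] shift that puts the carbonyl oxygen back into a ring (C2–O–C5), giving a 2,5-dialkylidene oxane fused to ring B; cut C1=C2 (lactone alkylidenation) to release the side chain; cut C5–C6 and C7–C8 of ring B (Diels–Alder).
- Enabling feature: the ring A carbonyl C2, C1 and the quaternary C8a, together with a C4a=C5 double bond placed in ring B, form a γ,δ-unsaturated ketone C2(=O)–C1–C8a–C4a=C5 (the Claisen retron). The C3–C4 bridge already ties the vinyl ether half to the allyl half.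
- Forward order: ring B and the lactone ring arise together by Diels–Alder; the side chain is joined by Takai–Utimoto alkylidenation; ring A arises in the key step by exchange of the ring oxygen for C1; hydrogenation and deprotection finish.
- Stereochemistry: side-chain carbinol from (R)-2-methylglycidol; the C6 carbinol from a malic-acid-derived (S)-dioxolane, which also directs the chelation-controlled endo Diels–Alder (C6 and C5–O). C5–O relays to C8a through the suprafacial shift; C4a is set by hydrogen-atom-transfer hydrogenation anti to the C8a methyl; C1 by equilibration.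

Key step: step 15

Remark: locants C1–C8a are those of the octahydronaphthalen-2(1H)-one core of the target (C2 carbonyl, C1 side-chain carbon, C4a/C8a ring fusion, C6 quaternary carbon of ring B) and are kept for the corresponding atoms of all precursors; compounds 1, 3, 8, 15 and 16 are taken as commercial.

**Route**

Step 1
Reactants: 1 3-methylbut-2-enal
Product: 2 (1E)-N-cyclohexyl-3-methylbut-2-en-1-imine
Conditions: cyclohexylamine, MgSO4, Et2O, 0 °C to rt
Reagents that add atoms: cyclohexylamine NC1CCCCC1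
Why: Imine condensation of the enal with a primary amine should give the 1-azadiene needed for regioselective α-functionalisation.

Step 2
Reactants: 2 (1E)-N-cyclohexyl-3-methylbut-2-en-1-imine; 3 tert-butyl prop-2-enoate
Product: 6 tert-butyl 4-formyl-5-methylhex-5-enoate, via lithium azadienide 4 (not isolated), via imine ester 5 (not isolated)
Conditions: LiN(iPr)2 (LDA), THF, −78 °C; then 3, −78 °C; then 1 M aq. HCl, 0 °C
Reagents that add atoms: water O
Why: γ-Deprotonation should give a 1-azapentadienyl anion that adds through its α-carbon to the acrylate (aza-enolate Michael addition), and imine hydrolysis releases the aldehyde; the new stereocentre is racemic and is erased in step 3.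

Step 3
Reactants: 6 tert-butyl 4-formyl-5-methylhex-5-enoate
Product: 7 5-(prop-1-en-2-yl)-3,4-dihydro-2H-pyran-2-one
Conditions: TsOH·H2O (5 mol%), toluene, reflux, Dean–Stark
Reagents that add atoms: none
Why: Acid should cleave the tert-butyl ester, close the 5-oxo acid to its hydroxy-lactone and dehydrate it toward the isopropenyl group (enol lactonisation), giving the conjugated 1-acyloxy diene.

Step 4
Reactants: 8 2-[(4S)-2,2-dimethyl-1,3-dioxolan-4-yl]ethan-1-ol
Product: 9 [(4S)-2,2-dimethyl-1,3-dioxolan-4-yl]acetaldehyde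
Conditions: TEMPO (10 mol%), PhI(OAc)2, CH2Cl2, rt
Reagents that add atoms: none
Why: Nitroxyl-catalysed oxidation of the primary alcohol should stop at the aldehyde and leave the acetonide and its stereocentre untouched.

Step 5
Reactants: 9 [(4S)-2,2-dimethyl-1,3-dioxolan-4-yl]acetaldehyde
Product: 10 2-[(4S)-2,2-dimethyl-1,3-dioxolan-4-yl]prop-2-enal
Conditions: 37% aq. HCHO, pyrrolidine (10 mol%), propionic acid (10 mol%), iPrOH, 45 °C
Reagents that add atoms: formaldehyde C=O
Why: Organocatalytic α-methylenation (Mannich condensation–elimination through the enamine) should give the 2-substituted acrolein without involving the dioxolane stereocentre.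

Step 6
Reactants: 7 5-(prop-1-en-2-yl)-3,4-dihydro-2H-pyran-2-one; 10 2-[(4S)-2,2-dimethyl-1,3-dioxolan-4-yl]prop-2-enal
Product: 11 (8R,8aS)-8-[(4S)-2,2-dimethyl-1,3-dioxolan-4-yl]-5-methyl-2-oxo-3,4,6,7,8,8a-hexahydro-2H-chromene-8-carbaldehyde
Conditions: Me2AlCl (2 equiv), CH2Cl2, −78 to −30 °C; then aq. potassium sodium tartrate
Reagents that add atoms: none
Why: Me2AlCl should bind the formyl oxygen and the proximal dioxolane oxygen in a six-membered chelate that locks the enal s-trans and shields the face carrying the dioxolane ring, so that in this Lewis-acid-promoted Diels–Alder reaction the diene adds to the open face with the formyl group endo and with its acyloxy-bearing terminus on the quaternary α-carbon (ortho/para rule for a 1-acyloxy-3-methyl diene), setting C6 and the C5–O centre cis to the formyl group.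

Step 7
Reactants: 11 (8R,8aS)-8-[(4S)-2,2-dimethyl-1,3-dioxolan-4-yl]-5-methyl-2-oxo-3,4,6,7,8,8a-hexahydro-2H-chromene-8-carbaldehyde
Product: 12 N-tosylhydrazone of 11 (E)
Conditions: TsNHNH2, MgSO4, THF, rt
Reagents that add atoms: 4-methylbenzenesulfonohydrazide Cc1ccc(cc1)S(=O)(=O)NN
Why: Hydrazone condensation at the only aldehyde should proceed without touching the lactone or the quaternary centre.

Step 8
Reactants: 12 N-tosylhydrazone of 11
Product: 14 (8S,8aS)-8-[(4S)-2,2-dimethyl-1,3-dioxolan-4-yl]-5,8-dimethyl-3,4,6,7,8,8a-hexahydro-2H-chromen-2-one, via N-boryl sulfonylhydrazine 13 (not isolated)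
Conditions: catecholborane, CHCl3, 0 °C; then NaOAc·3H2O, reflux
Reagents that add atoms: none
Why: Hydride addition to the C=N bond followed by acetate-induced loss of sulfinate and dinitrogen (reductive deoxygenation of a tosylhydrazone) should turn the formyl group into the C6 methyl group with all stereocentres unchanged.

Step 9
Reactants: 15 [(2R)-2-methyloxiran-2-yl]methanol; 16 but-3-en-1-ylmagnesium bromide
Product: 17 (2S)-2-methylhept-6-ene-1,2-diol
Conditions: CuI (10 mol%), THF, −30 to 0 °C; then 1 M aq. HCl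
Reagents that add atoms: none
Why: Copper-catalysed Grignard opening of the 2,2-disubstituted epoxide should occur at the unsubstituted carbon (SN2), so the tertiary carbinol keeps its configuration.

Step 10
Reactants: 17 (2S)-2-methylhept-6-ene-1,2-diol
Product: 18 (4S)-2,2,4-trimethyl-4-(pent-4-en-1-yl)-1,3-dioxolane
Conditions: 2,2-dimethoxypropane, PPTS (cat.), CH2Cl2, rt
Reagents that add atoms: 2,2-dimethoxypropane COC(C)(C)OC
Why: Acid-catalysed transketalisation should protect the 1,2-diol as its acetonide.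

Step 11
Reactants: 18 (4S)-2,2,4-trimethyl-4-(pent-4-en-1-yl)-1,3-dioxolane
Product: 20 4-[(4S)-2,2,4-trimethyl-1,3-dioxolan-4-yl]butanal, via ozonide 19 (not isolated)
Conditions: O3, CH2Cl2, −78 °C; then PPh3, −78 °C to rt
Reagents that add atoms: ozone [O-][O+]=O
Why: Ozonolysis of the terminal alkene with reductive work-up should give the aldehyde one carbon shorter.

Step 12
Reactants: 20 4-[(4S)-2,2,4-trimethyl-1,3-dioxolan-4-yl]butanal
Product: 21 hydrazone of 20
Conditions: N2H4·H2O (excess), EtOH, rt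
Reagents that add atoms: hydrazine NN
Why: Condensation with excess hydrazine should give the unsubstituted hydrazone and suppress azine formation.

Step 13
Reactants: 21 hydrazone of 20
Product: 22 (4S)-4-(4,4-dibromobutyl)-2,2,4-trimethyl-1,3-dioxolane
Conditions: CuBr2, LiOtBu, THF, 0 °C to rt
Reagents that add atoms: copper dibromide Br[Cu]Br
Why: Oxidation of the hydrazone by divalent copper to the diazoalkane and its bromination with loss of dinitrogen (gem-dibromination of hydrazones) should give the 1,1-dibromide under basic, acetonide-safe conditions.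

Step 14
Reactants: 14 (8S,8aS)-8-[(4S)-2,2-dimethyl-1,3-dioxolan-4-yl]-5,8-dimethyl-3,4,6,7,8,8a-hexahydro-2H-chromen-2-one; 22 (4S)-4-(4,4-dibromobutyl)-2,2,4-trimethyl-1,3-dioxolane
Product: 24 (2Z,8S,8aS)-8-[(4S)-2,2-dimethyl-1,3-dioxolan-4-yl]-5,8-dimethyl-2-{4-[(4S)-2,2,4-trimethyl-1,3-dioxolan-4-yl]butylidene}-3,4,6,7,8,8a-hexahydro-2H-chromene, via gem-dizinc reagent 23 (not isolated)
Conditions: Zn, PbCl2 (cat.), TiCl4, TMEDA, THF, 0 to 25 °C; filtration through basic alumina
Reagents that add atoms: none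
Why: Takai–Utimoto alkylidenation (gem-dizinc species transmetallated to low-valent titanium) should convert the lactone carbonyl into the exocyclic, mainly Z, enol ether and so join the side chain at C1=C2.

Step 15
Reactants: 24 (2Z,8S,8aS)-8-[(4S)-2,2-dimethyl-1,3-dioxolan-4-yl]-5,8-dimethyl-2-{4-[(4S)-2,2,4-trimethyl-1,3-dioxolan-4-yl]butylidene}-3,4,6,7,8,8a-hexahydro-2H-chromene
Product: 25 (1S,6S,8aR)-6-[(4S)-2,2-dimethyl-1,3-dioxolan-4-yl]-6,8a-dimethyl-1-{3-[(4S)-2,2,4-trimethyl-1,3-dioxolan-4-yl]propyl}-3,4,6,7,8,8a-hexahydronaphthalen-2(1H)-one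
Conditions: mesitylene (0.02 M, degassed), N,O-bis(trimethylsilyl)acetamide (0.1 equiv), sealed tube, 190 °C
Reagents that add atoms: none
Why: Proposed new method: heating the allyl vinyl ether C1=C2–O–C5–C4a=C8a should trigger a concerted [3,3] (Claisen) shift in which the C5–O bond breaks, C1 bonds to C8a and the former ring oxygen becomes the C2 carbonyl, so the oxane turns into carbocyclic ring A with exchange of O for C1; because C2 and C4a are tied by the C3–C4 bridge, the six-atom array can only fold into a boat (bicyclo[2.2.2]octane-like) transition state. The closest known reactions are the thermal Claisen ring expansions of 2-methylene-6-vinyl oxanes and 2-methylene-5-vinyl oxolanes (also enforced boats), the boat Cope rearrangement of 1,4-dimethylenecyclohexane and, for the O-to-C ring switch, the Ferrier carbocyclization; the 2,5-dialkylidene-oxane array used here has not been shown. Ring A closes as a six-membered ring in a formally 6-endo mode at the C4a=C8a alkene, with transposition of the double bond to C4a=C5. C8a is set by 1,3-chirality transfer, since the shift is suprafacial on the cyclohexenyl allyl unit and C1 therefore enters on the face from which the pseudoaxial C5–O bond departs (syn to the C6 methyl); C1 follows from the Z enol ether geometry (1S) and is corrected by equilibration in step 16. The step needs the [3,3] path to win over acid-induced migration of the exocyclic enol ether double bond into the oxane ring and over C5–O ionisation with recombination at C5, which the base-buffered, non-polar, dilute conditions and the gain of the C=O bond should secure; regiochemistry is fixed because only C8a is within bonding distance of C1 in the boat.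

Step 16
Reactants: 25 (1S,6S,8aR)-6-[(4S)-2,2-dimethyl-1,3-dioxolan-4-yl]-6,8a-dimethyl-1-{3-[(4S)-2,2,4-trimethyl-1,3-dioxolan-4-yl]propyl}-3,4,6,7,8,8a-hexahydronaphthalen-2(1H)-one
Product: 27 (1R,4aS,6S,8aS)-6-[(4S)-2,2-dimethyl-1,3-dioxolan-4-yl]-6,8a-dimethyl-1-{3-[(4S)-2,2,4-trimethyl-1,3-dioxolan-4-yl]propyl}octahydronaphthalen-2(1H)-one, via C1-epimeric trans-ketone 26 (not isolated)
Conditions: Mn(dpm)3 (10 mol%), PhSiH3, tBuOOH, iPrOH, rt; then K2CO3, MeOH, rt
Reagents that add atoms: none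
Why: Mukaiyama-type hydrogen-atom-transfer hydrogenation should place H on C5 and let the tertiary C4a radical take its hydrogen axially, anti to the vicinal C8a methyl, giving the trans-decalin; base then equilibrates the α-keto centre C1 toward the equatorial side chain (the axial epimer would be recycled).

Step 17
Reactants: 27 (1R,4aS,6S,8aS)-6-[(4S)-2,2-dimethyl-1,3-dioxolan-4-yl]-6,8a-dimethyl-1-{3-[(4S)-2,2,4-trimethyl-1,3-dioxolan-4-yl]propyl}octahydronaphthalen-2(1H)-one
Product: 28 (1R,4aS,6S,8aS)-6-[(1S)-1,2-dihydroxyethyl]-1-[(4S)-4,5-dihydroxy-4-methylpentyl]-6,8a-dimethyloctahydronaphthalen-2(1H)-one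
Conditions: 1 M aq. HCl, THF, rt
Reagents that add atoms: none
Why: Mild acid hydrolysis should remove both acetonides without affecting the ketone or the quaternary centres.

**Compound list**

1 | 3-methylbut-2-enal | CC(C)=CC=O | starting material
2 | (1E)-N-cyclohexyl-3-methylbut-2-en-1-imine | CC(C)=C/C=N/C1CCCCC1 | intermediate
3 | tert-butyl prop-2-enoate | C=CC(=O)OC(C)(C)C | starting material
4 | lithium cyclohexyl[(1E)-3-methylbuta-1,3-dien-1-yl]azanide | C=C(C)/C=C/N([Li])C1CCCCC1 | intermediate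
5 | tert-butyl 4-[(E)-(cyclohexylimino)methyl]-5-methylhex-5-enoate (racemic) | C=C(C)C(CCC(=O)OC(C)(C)C)/C=N/C1CCCCC1 | intermediate
6 | tert-butyl 4-formyl-5-methylhex-5-enoate (racemic) | C=C(C)C(C=O)CCC(=O)OC(C)(C)C | intermediate
7 | 5-(prop-1-en-2-yl)-3,4-dihydro-2H-pyran-2-one | CC(=C)C1=COC(=O)CC1 | intermediate
8 | 2-[(4S)-2,2-dimethyl-1,3-dioxolan-4-yl]ethan-1-ol | OCC[C@H]1COC(C)(C)O1 | starting material
9 | [(4S)-2,2-dimethyl-1,3-dioxolan-4-yl]acetaldehyde | O=CC[C@H]1COC(C)(C)O1 | intermediate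
10 | 2-[(4S)-2,2-dimethyl-1,3-dioxolan-4-yl]prop-2-enal | C=C(C=O)[C@H]1COC(C)(C)O1 | intermediate
11 | (8R,8aS)-8-[(4S)-2,2-dimethyl-1,3-dioxolan-4-yl]-5-methyl-2-oxo-3,4,6,7,8,8a-hexahydro-2H-chromene-8-carbaldehyde | O=C1CCC2=C(C)CC[C@](C=O)([C@H]3COC(C)(C)O3)[C@H]2O1 | intermediate
12 | 4-methyl-N'-[(E)-{(8R,8aS)-8-[(4S)-2,2-dimethyl-1,3-dioxolan-4-yl]-5-methyl-2-oxo-3,4,6,7,8,8a-hexahydro-2H-chromen-8-yl}methylidene]benzenesulfonohydrazide | O=C1CCC2=C(C)CC[C@](/C=N/NS(=O)(=O)c3ccc(C)cc3)([C@H]4COC(C)(C)O4)[C@H]2O1 | intermediate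
13 | N-(1,3,2-benzodioxaborol-2-yl)-N-{[(8R,8aS)-8-[(4S)-2,2-dimethyl-1,3-dioxolan-4-yl]-5-methyl-2-oxo-3,4,6,7,8,8a-hexahydro-2H-chromen-8-yl]methyl}-N'-tosylhydrazine | O=C1CCC2=C(C)CC[C@](CN(NS(=O)(=O)c3ccc(C)cc3)B4Oc5ccccc5O4)([C@H]6COC(C)(C)O6)[C@H]2O1 | intermediate
14 | (8S,8aS)-8-[(4S)-2,2-dimethyl-1,3-dioxolan-4-yl]-5,8-dimethyl-3,4,6,7,8,8a-hexahydro-2H-chromen-2-one | O=C1CCC2=C(C)CC[C@](C)([C@H]3COC(C)(C)O3)[C@H]2O1 | intermediate
15 | [(2R)-2-methyloxiran-2-yl]methanol | C[C@@]1(CO)CO1 | starting material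
16 | but-3-en-1-ylmagnesium bromide | C=CCC[Mg]Br | starting material
17 | (2S)-2-methylhept-6-ene-1,2-diol | C[C@@](O)(CO)CCCC=C | intermediate
18 | (4S)-2,2,4-trimethyl-4-(pent-4-en-1-yl)-1,3-dioxolane | C[C@]1(CCCC=C)COC(C)(C)O1 | intermediate
19 | 3-{3-[(4S)-2,2,4-trimethyl-1,3-dioxolan-4-yl]propyl}-1,2,4-trioxolane | C[C@]1(CCCC2OCOO2)COC(C)(C)O1 | intermediate
20 | 4-[(4S)-2,2,4-trimethyl-1,3-dioxolan-4-yl]butanal | C[C@]1(CCCC=O)COC(C)(C)O1 | intermediate
21 | (E)-{4-[(4S)-2,2,4-trimethyl-1,3-dioxolan-4-yl]butylidene}hydrazine | C[C@]1(CCC/C=N/N)COC(C)(C)O1 | intermediate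
22 | (4S)-4-(4,4-dibromobutyl)-2,2,4-trimethyl-1,3-dioxolane | C[C@]1(CCCC(Br)Br)COC(C)(C)O1 | intermediate
23 | (4S)-4-[4,4-bis(bromozincio)butyl]-2,2,4-trimethyl-1,3-dioxolane | C[C@]1(CCCC([Zn]Br)[Zn]Br)COC(C)(C)O1 | intermediate
24 | (2Z,8S,8aS)-8-[(4S)-2,2-dimethyl-1,3-dioxolan-4-yl]-5,8-dimethyl-2-{4-[(4S)-2,2,4-trimethyl-1,3-dioxolan-4-yl]butylidene}-3,4,6,7,8,8a-hexahydro-2H-chromene | C[C@]1(CCC/C=C2/CCC3=C(C)CC[C@](C)([C@H]4COC(C)(C)O4)[C@H]3O2)COC(C)(C)O1 | intermediate
25 | (1S,6S,8aR)-6-[(4S)-2,2-dimethyl-1,3-dioxolan-4-yl]-6,8a-dimethyl-1-{3-[(4S)-2,2,4-trimethyl-1,3-dioxolan-4-yl]propyl}-3,4,6,7,8,8a-hexahydronaphthalen-2(1H)-one | C[C@]4(CCC[C@@H]1C(=O)CCC2=C[C@@](C)([C@H]3COC(C)(C)O3)CC[C@@]21C)COC(C)(C)O4 | intermediate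
26 | (1S,4aS,6S,8aS)-6-[(4S)-2,2-dimethyl-1,3-dioxolan-4-yl]-6,8a-dimethyl-1-{3-[(4S)-2,2,4-trimethyl-1,3-dioxolan-4-yl]propyl}octahydronaphthalen-2(1H)-one | C[C@]4(CCC[C@@H]1C(=O)CC[C@H]2C[C@@](C)([C@H]3COC(C)(C)O3)CC[C@@]21C)COC(C)(C)O4 | intermediate
27 | (1R,4aS,6S,8aS)-6-[(4S)-2,2-dimethyl-1,3-dioxolan-4-yl]-6,8a-dimethyl-1-{3-[(4S)-2,2,4-trimethyl-1,3-dioxolan-4-yl]propyl}octahydronaphthalen-2(1H)-one | C[C@]4(CCC[C@H]1C(=O)CC[C@H]2C[C@@](C)([C@H]3COC(C)(C)O3)CC[C@@]21C)COC(C)(C)O4 | intermediate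
28 | (1R,4aS,6S,8aS)-6-[(1S)-1,2-dihydroxyethyl]-1-[(4S)-4,5-dihydroxy-4-methylpentyl]-6,8a-dimethyloctahydronaphthalen-2(1H)-one | C[C@@](O)(CO)CCC[C@H]1C(=O)CC[C@H]2C[C@@](C)([C@H](O)CO)CC[C@@]21C | target

**Step count and risks**

Total step count: 17. Longest linear sequence: 10 steps (steps 1–3, 6–8, 14–17).

Steps most likely to fail:

1. Step 15. The enforced boat geometry and the crowded C1–C8a bond (quaternary next to tertiary carbon) may raise the barrier so far that migration of the exocyclic enol ether double bond into the oxane ring (a dead end for the shift) or ionisation of the allylic C5–O bond outruns the rearrangement. The fallback uses known chemistry, sets out from lactone 14 and comes back at ketone 25. Methanolysis of 14 (K2CO3, MeOH) would give methyl 3-{(5S,6S)-5-[(4S)-2,2-dimethyl-1,3-dioxolan-4-yl]-6-hydroxy-2,5-dimethylcyclohex-1-en-1-yl}propanoate F1. Alkene 18 would be hydroborated and oxidised (9-BBN; NaOH, H2O2) to 5-[(4S)-2,2,4-trimethyl-1,3-dioxolan-4-yl]pentan-1-ol F2 and oxidised further (TEMPO, PhI(OAc)2, MeCN/H2O) to 5-[(4S)-2,2,4-trimethyl-1,3-dioxolan-4-yl]pentanoic acid F3. Esterification of F1 with F3 (carbodiimide, DMAP) would give the allylic ester F4. Ireland–Claisen rearrangement (excess LiN(iPr)2 and Me3SiCl, THF, −78 to 60 °C) would form C1–C8a suprafacially from the same C5–O centre and give the acid F5. Methylation (Me3SiCHN2) would give the dimethyl diester F6, Dieckmann condensation (KOtBu, THF) would close ring A at C2–C3 to the β-keto ester F7, and Krapcho dealkoxycarbonylation (LiCl, wet DMSO, 140 °C) would return 25 as C1 epimers that converge in step 16.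

2. Step 6. The acyloxy diene may react too slowly or polymerise under the Lewis acid before cycloaddition, and incomplete chelation would erode facial and endo selectivity. The fallback sets out from aldehyde 6 and comes back at lactone 11. Silylation of 6 (tBuMe2SiOTf, Et3N) would give the more electron-rich dienol ether tert-butyl (4E)-4-({[tert-butyl(dimethyl)silyl]oxy}methylidene)-5-methylhex-5-enoate F8. Its Diels–Alder reaction with 10 under the same chelating Lewis acid at −78 °C would give the monocyclic adduct tert-butyl 3-{(5S,6S)-6-{[tert-butyl(dimethyl)silyl]oxy}-5-[(4S)-2,2-dimethyl-1,3-dioxolan-4-yl]-5-formyl-2-methylcyclohex-1-en-1-yl}propanoate F9. Desilylation (HF·pyridine) and acid-mediated closure with loss of isobutene (anhydrous TsOH, toluene, 60 °C) would then form the lactone ring of 11 after, not during, the cycloaddition.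

3. Step 16. Hydrogen delivery to the C4a radical may occur on the face syn to the C8a methyl, because the desired face carries the syn-axial C6 methyl and C1 side chain, which would give the cis-fused ring system. The fallback puts C4a under thermodynamic control, sets out from 25 and comes back at target 28. Ketalisation of 25 (ethylene glycol, PPTS) would give the C2 ethylene ketal F10. Hydroboration–oxidation (BH3·THF; NaOH, H2O2) would give the C5 alcohol F11. Oxidation (Dess–Martin periodinane) and equilibration (NaOMe, MeOH) would give the trans-fused 5-ketone F12, in which C4a is α to a carbonyl. Wolff–Kishner reduction under forcing Huang-Minlon conditions (N2H4, KOH, diethylene glycol, 200 °C) would give the deoxygenated ketal F13. Hydrolysis of all three acetals (1 M aq. HCl, THF) and a short K2CO3/MeOH equilibration of C1 would lead to 28.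

**Further compounds**

F1 | step 15 | methyl 3-{(5S,6S)-5-[(4S)-2,2-dimethyl-1,3-dioxolan-4-yl]-6-hydroxy-2,5-dimethylcyclohex-1-en-1-yl}propanoate | COC(=O)CCC1=C(C)CC[C@](C)([C@H]2COC(C)(C)O2)[C@H]1O
F2 | step 15 | 5-[(4S)-2,2,4-trimethyl-1,3-dioxolan-4-yl]pentan-1-ol | C[C@]1(CCCCCO)COC(C)(C)O1
F3 | step 15 | 5-[(4S)-2,2,4-trimethyl-1,3-dioxolan-4-yl]pentanoic acid | C[C@]1(CCCCC(=O)O)COC(C)(C)O1
F4 | step 15 | (1S,6S)-6-[(4S)-2,2-dimethyl-1,3-dioxolan-4-yl]-2-(3-methoxy-3-oxopropyl)-3,6-dimethylcyclohex-2-en-1-yl 5-[(4S)-2,2,4-trimethyl-1,3-dioxolan-4-yl]pentanoate | COC(=O)CCC1=C(C)CC[C@](C)([C@H]2COC(C)(C)O2)[C@H]1OC(=O)CCCC[C@@]3(C)COC(C)(C)O3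
F5 | step 15 | 2-{4-[(4S)-2,2-dimethyl-1,3-dioxolan-4-yl]-2-(3-methoxy-3-oxopropyl)-1,4-dimethylcyclohex-2-en-1-yl}-5-[(4S)-2,2,4-trimethyl-1,3-dioxolan-4-yl]pentanoic acid (ring centres as in 25, acid α-carbon unassigned) | COC(=O)CCC1=C[C@@](C)([C@H]2COC(C)(C)O2)CC[C@]1(C)C(CCC[C@@]3(C)COC(C)(C)O3)C(=O)O
F6 | step 15 | methyl ester of F5 (dimethyl diester) | COC(=O)CCC1=C[C@@](C)([C@H]2COC(C)(C)O2)CC[C@]1(C)C(CCC[C@@]3(C)COC(C)(C)O3)C(=O)OC
F7 | step 15 | methyl 7-[(4S)-2,2-dimethyl-1,3-dioxolan-4-yl]-4a,7-dimethyl-3-oxo-4-{3-[(4S)-2,2,4-trimethyl-1,3-dioxolan-4-yl]propyl}-1,2,3,4,4a,5,6,7-octahydronaphthalene-2-carboxylate (ring centres as in 25) | COC(=O)C1CC2=C[C@@](C)([C@H]3COC(C)(C)O3)CC[C@]2(C)C(CCC[C@@]4(C)COC(C)(C)O4)C1=O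
F8 | step 6 | tert-butyl (4E)-4-({[tert-butyl(dimethyl)silyl]oxy}methylidene)-5-methylhex-5-enoate | CC(=C)/C(CCC(=O)OC(C)(C)C)=C/O[Si](C)(C)C(C)(C)C
F9 | step 6 | tert-butyl 3-{(5S,6S)-6-{[tert-butyl(dimethyl)silyl]oxy}-5-[(4S)-2,2-dimethyl-1,3-dioxolan-4-yl]-5-formyl-2-methylcyclohex-1-en-1-yl}propanoate | CC1=C(CCC(=O)OC(C)(C)C)[C@H](O[Si](C)(C)C(C)(C)C)[C@@](C=O)([C@H]2COC(C)(C)O2)CC1
F10 | step 16 | C2 ethylene ketal of 25 | C[C@]4(CCC[C@@H]1C5(OCCO5)CCC2=C[C@@](C)([C@H]3COC(C)(C)O3)CC[C@@]21C)COC(C)(C)O4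
F11 | step 16 | C5 alcohol from hydroboration of F10 (C4a and C5 as a mixture) | C[C@]4(CCC[C@@H]1C5(OCCO5)CCC2C(O)[C@@](C)([C@H]3COC(C)(C)O3)CC[C@@]21C)COC(C)(C)O4
F12 | step 16 | trans-fused 5-ketone (C2 ethylene ketal, C4a–H anti to the C8a methyl) | C[C@]4(CCC[C@@H]1C5(OCCO5)CC[C@H]2C(=O)[C@@](C)([C@H]3COC(C)(C)O3)CC[C@@]21C)COC(C)(C)O4
F13 | step 16 | C2 ethylene ketal of 26 | C[C@]4(CCC[C@@H]1C5(OCCO5)CC[C@H]2C[C@@](C)([C@H]3COC(C)(C)O3)CC[C@@]21C)COC(C)(C)O4
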